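**Retrosynthetic overview**

1. Target ⇐ veratroylation at O6 and 6‑OH‑directed epoxidation of jaeschkeanadiol 23 ⇐ removal of the C10 carbonyl (dithiolane) and β‑elimination of the C8 oxygen from triol ketal 20.
2. 5‑H and 6‑OH of 20 ⇐ silicon‑tethered hydrosilylation of the Δ5 alkene 17, anchored on the C8 oxygen. 17 ⇐ eliminative cleavage of a temporary C5–O bond (oxygen bridge C5–O–C8) through the C6 ketone hydrazone. C4 carbinol ⇐ isopropyl addition to the bridged ketone 10.
3. Key disconnection: bonds C1–C5 and C8–C9 in one intramolecular (4+3) cycloaddition of an oxyallyl cation (C9–C10–C1) with a 2‑methylfuran (C5–C6–C7–C8 plus its oxygen), tethered through C2–C3–C4. The cyclopentane and the cycloheptene close together; the oxirane is formed last.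
4. Enabling feature: in the seven‑membered ring the four‑carbon unit C5–C8 ends at C8, which carries a methyl group and an oxygen (a dearomatized 2‑methylfuran). It is flanked by the three‑carbon unit C9–C10–C1, whose quaternary C1 is a stabilized cation terminus. The five‑membered ring C1–C5 serves as the tether ring.
5. Acyclic precursor 7 ⇐ 5‑methylfurfural, an allylborane and 3‑methylbut‑3‑en‑2‑one.

Key step: step 5

Remark (locants): bicyclic and tricyclic compounds carry the daucane locants of the target (C1 ring‑fusion carbon with methyl, C2, C3, C4 carbinol carbon with isopropyl, C5 ring‑fusion CH, C6 acyloxy carbon, C7, C8 methyl‑bearing carbon, C9, C10); β is the face of the C1 methyl group and α the face of H‑5, so the target is the 8α,9α‑epoxide of jaeschkeanadiol 6‑O‑veratrate.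
Remark (chemistry): compound 7 is formed as both epimers at the chlorine‑bearing carbon, which is of no consequence because that carbon becomes the planar terminus of the oxyallyl cation.

**Step 1**
Reactants: 1 5‑methylfurfural
Product: 2 (R)‑1‑(5‑methylfuran‑2‑yl)but‑3‑en‑1‑ol
Conditions: (+)‑Ipc2B(allyl) [from (−)‑α‑pinene], Et2O, −78 °C; then NaOH, H2O2
Reagents that add atoms: (+)‑B‑allyldiisopinocampheylborane, C=CCB([C@H]1C[C@H]2C[C@@H]([C@@H]1C)C2(C)C)[C@H]1C[C@H]2C[C@@H]([C@@H]1C)C2(C)C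
Why: Brown asymmetric allylboration through a chair six‑membered transition state, in which the reagent derived from (−)‑α‑pinene should add to the Re face of the aromatic aldehyde and so give the (R)‑carbinol.

**Step 2**
Reactants: 2 (R)‑1‑(5‑methylfuran‑2‑yl)but‑3‑en‑1‑ol
Product: 3 (R)‑triethyl{[1‑(5‑methylfuran‑2‑yl)but‑3‑en‑1‑yl]oxy}silane
Conditions: Et3SiCl, imidazole, CH2Cl2, 0 °C to rt
Reagents that add atoms: chlorotriethylsilane, CC[Si](Cl)(CC)CC
Why: Standard silylation of a secondary alcohol; the ether blocks capture of the later cation by oxygen and serves as the stereocontrolling group in step 5.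

**Step 3**
Reactants: 3 (R)‑triethyl{[1‑(5‑methylfuran‑2‑yl)but‑3‑en‑1‑yl]oxy}silane; 4 3‑methylbut‑3‑en‑2‑one
Product: 5 (3E,6R)‑3‑methyl‑6‑(5‑methylfuran‑2‑yl)‑6‑(triethylsilyloxy)hex‑3‑en‑2‑one
Conditions: RuCl2(H2IMes)(=CH‑C6H4‑2‑OiPr) (second‑generation Hoveyda–Grubbs catalyst, 5 mol %), 4 (5 equiv), CH2Cl2, 40 °C
Reagents that add atoms: none
Why: Olefin cross‑metathesis of a terminal alkene with a 1,1‑disubstituted enone, driven by loss of ethene; the alkene geometry is irrelevant because the double bond is reduced in step 4.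

**Step 4**
Reactants: 5 (3E,6R)‑3‑methyl‑6‑(5‑methylfuran‑2‑yl)‑6‑(triethylsilyloxy)hex‑3‑en‑2‑one
Product: 7 (6R)‑3‑chloro‑3‑methyl‑6‑(5‑methylfuran‑2‑yl)‑6‑(triethylsilyloxy)hexan‑2‑one, via triethylsilyl enol ether 6 (not isolated)
Conditions: Et3SiH, RhCl(PPh3)3 (2 mol %), THF, 50 °C; then NCS, THF, −20 to 0 °C
Reagents that add atoms: N‑chlorosuccinimide, ClN1C(=O)CCC1=O
Why: Rhodium‑catalysed 1,4‑hydrosilylation gives the tetrasubstituted silyl enol ether regiospecifically, and electrophilic chlorination of that enol ether, which is far more nucleophilic than the 2,5‑dialkylfuran, should place chlorine only on the tertiary α‑carbon.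

**Step 5**
Reactants: 7 (6R)‑3‑chloro‑3‑methyl‑6‑(5‑methylfuran‑2‑yl)‑6‑(triethylsilyloxy)hexan‑2‑one
Product: 8 5α,8α‑epoxy‑1β,8β‑dimethyl‑4α‑(triethylsilyloxy)bicyclo[5.3.0]dec‑6‑en‑10‑one (oxygen‑bridged cycloadduct)
Conditions: Et3N (3 equiv), CF3CH2OH, 0 °C to rt
Reagents that add atoms: none
Why: Et3N enolizes the methyl ketone toward C9 and the tertiary C1–Cl bond ionizes to the oxyallyl cation C9–C10(O−)–C1(+), which adds across the 2‑ and 5‑positions of the tethered furan (the future C5 and C8) in a (4+3) cycloaddition that dearomatizes the heteroarene. The closest known reaction type is the (4+3) cycloaddition of oxyallyl cations, generated from α‑chloro ketones with an amine in a fluorinated alcohol, with furans, including intramolecular cases with three‑atom tethers. The cyclopentane closes as the tether ring through bond C1–C5 and the cycloheptenone as the cycloaddition ring through bond C8–C9, the furan oxygen becoming a one‑atom bridge C5–O–C8. C5 and C8 are tied together by suprafacial addition to the planar furan, and C1 follows from ring strain, because only the adduct with C2 on the face of the oxygen bridge has a small C4–C5–C1–C2 dihedral angle and can hold the five‑membered ring, which puts the C1 methyl anti to the bridge as the target requires. The absolute sense comes from C4: allylic 1,3‑strain with the furan 3‑H keeps the carbinol hydrogen in the furan plane, the tether reaches the cation on one face and OSiEt3 points to the other, so the (R)‑carbinol should give the ring fusion of the target with OSiEt3 on the α face. The step needs cycloaddition to outrun loss of HCl and solvent capture, which the five‑ring tether and the electron‑rich 2,5‑dialkylfuran should secure.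

**Step 6**
Reactants: 8 5α,8α‑epoxy‑1β,8β‑dimethyl‑4α‑(triethylsilyloxy)bicyclo[5.3.0]dec‑6‑en‑10‑one
Product: 9 5α,8α‑epoxy‑10,10‑(ethylenedioxy)‑1β,8β‑dimethylbicyclo[5.3.0]dec‑6‑en‑4α‑ol
Conditions: HOCH2CH2OH, HC(OEt)3, p‑TsOH·H2O (cat.), CH2Cl2, rt
Reagents that add atoms: ethane‑1,2‑diol, OCCO
Why: Acid‑catalysed ketalization with orthoformate as water scavenger masks the C10 ketone for the organometallic, hydrazine and silane steps, and the acid‑labile triethylsilyl ether should be cleaved in the same operation.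

**Step 7**
Reactants: 9 5α,8α‑epoxy‑10,10‑(ethylenedioxy)‑1β,8β‑dimethylbicyclo[5.3.0]dec‑6‑en‑4α‑ol
Product: 10 5α,8α‑epoxy‑10,10‑(ethylenedioxy)‑1β,8β‑dimethylbicyclo[5.3.0]dec‑6‑en‑4‑one
Conditions: Dess–Martin periodinane, CH2Cl2, rt
Reagents that add atoms: none
Why: Dess–Martin oxidation of the only free alcohol under neutral conditions; the C4 stereocentre has done its work in step 5 and is removed on purpose.

**Step 8**
Reactants: 10 5α,8α‑epoxy‑10,10‑(ethylenedioxy)‑1β,8β‑dimethylbicyclo[5.3.0]dec‑6‑en‑4‑one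
Product: 11 5α,8α‑epoxy‑10,10‑(ethylenedioxy)dauc‑6‑en‑4β‑ol (4α‑isopropyl)
Conditions: iPrMgCl, LaCl3·2LiCl, THF, −78 to 0 °C; aq. NH4Cl
Reagents that add atoms: isopropylmagnesium chloride, CC(C)[Mg]Cl
Why: Lanthanum‑promoted Grignard addition (suppressing reduction and enolization) should occur on the α face next to the small bridging oxygen, which can also chelate the metal, because the β face is screened by H‑6 of the etheno bridge lying in the trajectory; this gives the 4α‑isopropyl‑4β‑ol of the target.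

**Step 9**
Reactants: 11 5α,8α‑epoxy‑10,10‑(ethylenedioxy)dauc‑6‑en‑4β‑ol
Product: 14 5α,8α‑epoxy‑10,10‑(ethylenedioxy)daucane‑4β,6α‑diol, via dimethylsilyl ether 12 (not isolated), via cyclic siloxane 13 (not isolated)
Conditions: HMe2SiCl, Et3N, DMAP (cat.), CH2Cl2, rt; then Pt2[(CH2=CHSiMe2)2O]3 (Karstedt catalyst, 0.5 mol %), toluene, 60 °C; then KF, KHCO3, 30 % H2O2, THF/MeOH, rt
Reagents that add atoms: hydrogen peroxide, OO
Why: Tamao–Ito intramolecular hydrosilylation (5‑exo) from the 4β‑oxygen, which lies in the plane of the C6=C7 bond next to C6, should deliver silicon to C6 only, and Tamao–Fleming oxidation with retention then gives the C6 alcohol; only this regiochemistry matters because C6 is oxidized in step 10.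

**Step 10**
Reactants: 14 5α,8α‑epoxy‑10,10‑(ethylenedioxy)daucane‑4β,6α‑diol
Product: 15 5α,8α‑epoxy‑10,10‑(ethylenedioxy)‑4β‑hydroxydaucan‑6‑one
Conditions: Dess–Martin periodinane, CH2Cl2, rt
Reagents that add atoms: none
Why: Dess–Martin oxidation of the only secondary alcohol (the tertiary 4‑OH cannot react) gives a ketone whose α‑carbon C5 carries the oxygen bridge.

**Step 11**
Reactants: 15 5α,8α‑epoxy‑10,10‑(ethylenedioxy)‑4β‑hydroxydaucan‑6‑one
Product: 17 10,10‑(ethylenedioxy)dauc‑5‑ene‑4β,8α‑diol, via hydrazone 16 (not isolated)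
Conditions: N2H4·H2O, EtOH, 60 °C; then KOtBu (cat.), DMSO, rt
Reagents that add atoms: none
Why: Kishner–Leonard eliminative reduction, in which the hydrazone anion expels the α‑alkoxide (the bridge oxygen at C5) and the vinyl diazene loses N2, should place the alkene at C5=C6 and leave the oxygen on C8 as the 8α‑alcohol with the configuration set in step 5.

**Step 12**
Reactants: 17 10,10‑(ethylenedioxy)dauc‑5‑ene‑4β,8α‑diol
Product: 20 10,10‑(ethylenedioxy)‑5αH‑daucane‑4β,6α,8α‑triol, via dimethylsilyl ether 18 (not isolated), via cyclic siloxane 19 (not isolated)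
Conditions: HMe2SiCl (1.1 equiv), Et3N, CH2Cl2, −20 °C; then Pt2[(CH2=CHSiMe2)2O]3 (0.5 mol %), toluene, 60 °C; then KF, KHCO3, 30 % H2O2, THF/MeOH, rt
Reagents that add atoms: hydrogen peroxide, OO
Why: The less hindered tertiary 8α‑OH should be silylated in preference to the 4‑OH (flanked by isopropyl and the fully substituted C5), and Tamao–Ito 5‑exo hydrosilylation then delivers H to C5 and Si to C6 suprafacially on the α face where the C8 oxygen sits, so that Tamao–Fleming oxidation with retention gives 5α‑H (trans ring fusion) and 6α‑OH.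

**Step 13**
Reactants: 20 10,10‑(ethylenedioxy)‑5αH‑daucane‑4β,6α,8α‑triol
Product: 21 4β,6α‑dihydroxy‑5αH‑dauc‑8‑en‑10‑one
Conditions: 2 M HCl, THF, 40 °C
Reagents that add atoms: water, O
Why: Ketal hydrolysis frees the C10 ketone, and the tertiary β‑hydroxy ketone should dehydrate toward C9, the only enolizable position because C1 is quaternary, to give the conjugated C8=C9 enone.

**Step 14**
Reactants: 21 4β,6α‑dihydroxy‑5αH‑dauc‑8‑en‑10‑one
Product: 22 10,10‑(ethylenedithio)‑5αH‑dauc‑8‑ene‑4β,6α‑diol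
Conditions: HSCH2CH2SH, BF3·OEt2 (cat.), CH2Cl2, −20 to 0 °C
Reagents that add atoms: ethane‑1,2‑dithiol, SCCS
Why: Lewis‑acid‑catalysed dithioketalization of an α,β‑unsaturated ketone, which in the classical enone cases keeps the double bond in place.

**Step 15**
Reactants: 22 10,10‑(ethylenedithio)‑5αH‑dauc‑8‑ene‑4β,6α‑diol
Product: 23 5αH‑dauc‑8‑ene‑4β,6α‑diol (jaeschkeanadiol)
Conditions: Raney Ni (W‑2, deactivated in acetone), EtOH, reflux
Reagents that add atoms: none
Why: Mozingo desulfurization should convert C10 into a methylene group and, with deactivated nickel, leave the trisubstituted C8=C9 alkene where the enone placed it.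

**Step 16**
Reactants: 23 5αH‑dauc‑8‑ene‑4β,6α‑diol
Product: 24 8α,9α‑epoxy‑5αH‑daucane‑4β,6α‑diol
Conditions: VO(acac)2 (5 mol %), t‑BuOOH, CH2Cl2, 0 °C to rt
Reagents that add atoms: tert‑butyl hydroperoxide, CC(C)(C)OO
Why: Vanadium‑catalysed epoxidation directed by the homoallylic 6α‑hydroxyl should deliver oxygen to the α face, which is also the face opposite the C1 methyl group.

**Step 17**
Reactants: 24 8α,9α‑epoxy‑5αH‑daucane‑4β,6α‑diol; 25 3,4‑dimethoxybenzoyl chloride
Product: 26 8α,9α‑epoxy‑4β‑hydroxy‑5αH‑daucan‑6α‑yl 3,4‑dimethoxybenzoate (target)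
Conditions: Et3N, DMAP (cat.), CH2Cl2, 0 °C to rt
Reagents that add atoms: none
Why: DMAP‑catalysed acylation of the only secondary alcohol; the tertiary 4‑OH and the epoxide should not react under these mild basic conditions.

**Compound list**

1 | 5‑methylfurfural | Cc1ccc(C=O)o1 | starting material
2 | (R)‑1‑(5‑methylfuran‑2‑yl)but‑3‑en‑1‑ol | C=CC[C@@H](O)c1ccc(C)o1 | intermediate
3 | (R)‑triethyl{[1‑(5‑methylfuran‑2‑yl)but‑3‑en‑1‑yl]oxy}silane | C=CC[C@@H](O[Si](CC)(CC)CC)c1ccc(C)o1 | intermediate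
4 | 3‑methylbut‑3‑en‑2‑one | CC(=C)C(C)=O | starting material
5 | (3E,6R)‑3‑methyl‑6‑(5‑methylfuran‑2‑yl)‑6‑(triethylsilyloxy)hex‑3‑en‑2‑one | CC(=O)/C(C)=C/C[C@@H](O[Si](CC)(CC)CC)c1ccc(C)o1 | intermediate
6 | (6R)‑3‑methyl‑6‑(5‑methylfuran‑2‑yl)‑2,6‑bis(triethylsilyloxy)hex‑2‑ene (E/Z mixture, not isolated) | CC(O[Si](CC)(CC)CC)=C(C)CC[C@@H](O[Si](CC)(CC)CC)c1ccc(C)o1 | intermediate
7 | (6R)‑3‑chloro‑3‑methyl‑6‑(5‑methylfuran‑2‑yl)‑6‑(triethylsilyloxy)hexan‑2‑one (both C3 epimers) | CC(=O)C(C)(Cl)CC[C@@H](O[Si](CC)(CC)CC)c1ccc(C)o1 | intermediate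
8 | 5α,8α‑epoxy‑1β,8β‑dimethyl‑4α‑(triethylsilyloxy)bicyclo[5.3.0]dec‑6‑en‑10‑one | CC[Si](CC)(CC)O[C@@H]1CC[C@]2(C)C(=O)C[C@]3(C)O[C@]12C=C3 | intermediate
9 | 5α,8α‑epoxy‑10,10‑(ethylenedioxy)‑1β,8β‑dimethylbicyclo[5.3.0]dec‑6‑en‑4α‑ol | O[C@@H]1CC[C@]2(C)C3(OCCO3)C[C@]4(C)O[C@]12C=C4 | intermediate
10 | 5α,8α‑epoxy‑10,10‑(ethylenedioxy)‑1β,8β‑dimethylbicyclo[5.3.0]dec‑6‑en‑4‑one | O=C1CC[C@]2(C)C3(OCCO3)C[C@]4(C)O[C@]12C=C4 | intermediate
11 | 5α,8α‑epoxy‑10,10‑(ethylenedioxy)dauc‑6‑en‑4β‑ol | CC(C)[C@]1(O)CC[C@]2(C)C3(OCCO3)C[C@]4(C)O[C@]12C=C4 | intermediate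
12 | 4‑O‑dimethylsilyl ether of 11 (not isolated) | CC(C)[C@]1(O[SiH](C)C)CC[C@]2(C)C3(OCCO3)C[C@]4(C)O[C@]12C=C4 | intermediate
13 | cyclic siloxane, 4β‑O–SiMe2–C6α, of 5α,8α‑epoxy‑10,10‑(ethylenedioxy)daucane (not isolated) | CC(C)[C@]1(O[Si]5(C)C)CC[C@]2(C)C3(OCCO3)C[C@]4(C)O[C@]12[C@@H]5C4 | intermediate
14 | 5α,8α‑epoxy‑10,10‑(ethylenedioxy)daucane‑4β,6α‑diol | CC(C)[C@]1(O)CC[C@]2(C)C3(OCCO3)C[C@]4(C)O[C@]12[C@@H](O)C4 | intermediate
15 | 5α,8α‑epoxy‑10,10‑(ethylenedioxy)‑4β‑hydroxydaucan‑6‑one | CC(C)[C@]1(O)CC[C@]2(C)C3(OCCO3)C[C@]4(C)O[C@]12C(=O)C4 | intermediate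
16 | hydrazone of 15 (not isolated) | CC(C)[C@]1(O)CC[C@]2(C)C3(OCCO3)C[C@]4(C)O[C@]12C(=NN)C4 | intermediate
17 | 10,10‑(ethylenedioxy)dauc‑5‑ene‑4β,8α‑diol | CC(C)[C@]1(O)CC[C@@]2(C)C1=CC[C@@](C)(O)CC23OCCO3 | intermediate
18 | 8‑O‑dimethylsilyl ether of 17 (not isolated) | CC(C)[C@]1(O)CC[C@@]2(C)C1=CC[C@@](C)(O[SiH](C)C)CC23OCCO3 | intermediate
19 | cyclic siloxane, 8α‑O–SiMe2–C6α, of 10,10‑(ethylenedioxy)‑5αH‑daucan‑4β‑ol (not isolated) | CC(C)[C@]1(O)CC[C@@]2(C)[C@H]1[C@@H]4C[C@@](C)(O[Si]4(C)C)CC23OCCO3 | intermediate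
20 | 10,10‑(ethylenedioxy)‑5αH‑daucane‑4β,6α,8α‑triol | CC(C)[C@]1(O)CC[C@@]2(C)[C@H]1[C@@H](O)C[C@@](C)(O)CC23OCCO3 | intermediate
21 | 4β,6α‑dihydroxy‑5αH‑dauc‑8‑en‑10‑one | CC(C)[C@]1(O)CC[C@@]2(C)[C@H]1[C@@H](O)CC(C)=CC2=O | intermediate
22 | 10,10‑(ethylenedithio)‑5αH‑dauc‑8‑ene‑4β,6α‑diol | CC(C)[C@]1(O)CC[C@@]2(C)[C@H]1[C@@H](O)CC(C)=CC23SCCS3 | intermediate
23 | 5αH‑dauc‑8‑ene‑4β,6α‑diol (jaeschkeanadiol) | CC(C)[C@]1(O)CC[C@@]2(C)[C@H]1[C@@H](O)CC(C)=CC2 | intermediate
24 | 8α,9α‑epoxy‑5αH‑daucane‑4β,6α‑diol | CC(C)[C@]1(O)CC[C@@]2(C)[C@H]1[C@@H](O)C[C@@]3(C)O[C@H]3C2 | intermediate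
25 | 3,4‑dimethoxybenzoyl chloride | COc1ccc(C(Cl)=O)cc1OC | starting material
26 | 8α,9α‑epoxy‑4β‑hydroxy‑5αH‑daucan‑6α‑yl 3,4‑dimethoxybenzoate | COc1ccc(C(=O)O[C@H]2C[C@@]3(C)O[C@H]3C[C@@]3(C)CC[C@@](O)(C(C)C)[C@H]23)cc1OC | target

**Total step count:** 17. **Longest linear sequence:** 17 steps (from 5‑methylfurfural).

**Steps most likely to fail**

1. Step 5. Loss of HCl from the tertiary chloride back to enone 5, together with capture of the cation by the solvent, may outrun the cycloaddition. Fallback: it sets out from 5 and returns at 8. The rhodium‑catalysed hydrosilylation of step 4 is followed by hydrolysis of 6 (K2CO3, MeOH) to give (6R)‑3‑methyl‑6‑(5‑methylfuran‑2‑yl)‑6‑(triethylsilyloxy)hexan‑2‑one F1. LiN(iPr)2 and Me3SiCl (THF, −78 °C) give the less substituted enol ether (6R)‑3‑methyl‑6‑(5‑methylfuran‑2‑yl)‑6‑(triethylsilyloxy)‑2‑(trimethylsilyloxy)hex‑1‑ene F2. NCS then gives (6R)‑1‑chloro‑3‑methyl‑6‑(5‑methylfuran‑2‑yl)‑6‑(triethylsilyloxy)hexan‑2‑one F3, which has no hydrogen in position for loss of HCl. NaOCH2CF3 in CF3CH2OH should enolize F3 toward the tertiary carbon and ionize the primary chloride to the same oxyallyl cation, which closes to 8.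

2. Step 11. Base may trigger β‑elimination of the C8 oxygen or retro‑aldol cleavage at the hydrazone stage, or the hydrazone may simply be reduced to the methylene compound without C5–O cleavage. Fallback: it sets out from 15 and returns at 20, replacing steps 11 and 12. SmI2 (THF/MeOH, −78 °C) cleaves the α‑alkoxy ketone reductively to 10,10‑(ethylenedioxy)‑4β,8α‑dihydroxy‑5αH‑daucan‑6‑one F4. Protonation of the samarium enolate at C5 is expected on the α face, under the released C8 alkoxide, and the ring fusion can be equilibrated through the enol if needed. A Narasaka–Prasad 1,3‑syn reduction directed by the 8α‑hydroxyl (Et2BOMe, NaBH4, THF/MeOH, −78 °C) then gives 20.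

3. Step 15. The C8=C9 double bond may migrate or be saturated on the nickel surface, and in step 14 the thiol may add in conjugate fashion to the hindered enone instead of forming the dithiolane. Fallback: it sets out from 21 and returns at 23, replacing steps 14 and 15. Luche reduction (NaBH4, CeCl3·7H2O, MeOH, −78 °C) gives the allylic alcohol 5αH‑dauc‑8‑ene‑4β,6α,10‑triol F5. Ionic hydrogenolysis (Et3SiH, BF3·OEt2, CH2Cl2, −78 °C) through the allyl cation, with hydride delivery to the less substituted terminus C10, should then give 23.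

**Further compounds**

F1 | step 5 | (6R)‑3‑methyl‑6‑(5‑methylfuran‑2‑yl)‑6‑(triethylsilyloxy)hexan‑2‑one | CC(=O)C(C)CC[C@@H](O[Si](CC)(CC)CC)c1ccc(C)o1
F2 | step 5 | (6R)‑3‑methyl‑6‑(5‑methylfuran‑2‑yl)‑6‑(triethylsilyloxy)‑2‑(trimethylsilyloxy)hex‑1‑ene | C=C(O[Si](C)(C)C)C(C)CC[C@@H](O[Si](CC)(CC)CC)c1ccc(C)o1
F3 | step 5 | (6R)‑1‑chloro‑3‑methyl‑6‑(5‑methylfuran‑2‑yl)‑6‑(triethylsilyloxy)hexan‑2‑one | ClCC(=O)C(C)CC[C@@H](O[Si](CC)(CC)CC)c1ccc(C)o1
F4 | step 11 | 10,10‑(ethylenedioxy)‑4β,8α‑dihydroxy‑5αH‑daucan‑6‑one | CC(C)[C@]1(O)CC[C@@]2(C)[C@H]1C(=O)C[C@@](C)(O)CC23OCCO3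
F5 | step 15 | 5αH‑dauc‑8‑ene‑4β,6α,10‑triol (C10 epimers) | CC(C)[C@]1(O)CC[C@@]2(C)[C@H]1[C@@H](O)CC(C)=CC2O
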